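**Retrosynthetic overview**

1. Feature: C8 of ring A lies between O1 and O7 and bears C3', the benzylic carbon of the hexanoate arm and the only stereocentre outside ring B. In a symmetric 3,5-bis(benzyloxy)phenol the free hydroxyl (future O1) steers an enal to its ortho carbon (future C8) and then traps the aldehyde as a lactol, so the C8–C3' bond and (R)-C3' come from one organocatalytic step.
2. C6–prenyl: aromatic Claisen rearrangement of a 7-O-(1,1-dimethylallyl) ether, after hydrogenolysis of the benzyl ethers.
3. Ring B: C4–C4a by intramolecular Friedel–Crafts acylation; O1–C2 by Mitsunobu inversion of the anti hydroxy ester from a Fráter–Seebach methylation, which fixes the cis (2R,3S) pair.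
4. Hexanoate arm: lactol, then lactone, then methanolysis, which gives the methyl ester and frees O1.
5. Ring order: ring A is bought; a temporary lactol/lactone ring is closed in step 1 and opened in step 3; ring B is closed in step 7.

Key step: step 1

Remarks on the chemistry: chroman-4-one numbering is used (O1, C2, C3, C4, C4a, C5–C8, C8a; ring A the arene, ring B the pyranone), side-chain carbons are primed (C1' ester carbon, C3' benzylic), and the target is read as (2R,3S,3'R), that is cis-2,3-dimethyl. Assumption: the (S)-configured prolinol silyl ether is taken to give (R)-C3' by the usual shielding model; should lactone 5 prove to be the antipode, the (R)-catalyst is used and nothing else changes.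

**Route**

Step 1
Reactants: 1 3,5-bis(benzyloxy)phenol; 2 (E)-hex-2-enal
Product: 4 (4R)-5,7-bis(benzyloxy)-4-propylchroman-2-ol, via hydroxy aldehyde 3 (not isolated)
Conditions: (S)-2-[diphenyl(trimethylsilyloxy)methyl]pyrrolidine (20 mol%), PhCO2H (20 mol%), 2 (1.2 equiv), PhMe, 0 °C
Reagents that add atoms: none
Why: The amine condenses with 2 to an (E)-iminium ion whose s-trans enal has one face covered by the silyloxydiphenylmethyl arm; phenol 1, reacting as an enol through a carbon ortho to its hydroxyl, adds to C3' from the open face, the ring re-aromatises, and hydrolysis of the enamine releases aldehyde 3 and the catalyst. The closest known reaction type is the iminium-catalysed enantioselective Friedel–Crafts alkylation with hemiacetal closure of naphthols and electron-rich phenols with enals. The one ring formed, the lactol ring, closes by 6-exo-trig addition of the phenolic oxygen to the aldehyde carbonyl. The single new stereocentre C3' is set by the catalyst, whose (S)-pyrrolidine arm blocks the face leading to (S), so (R) should result; the lactol carbon is left as both anomers and is removed as a stereocentre in step 2. The step needs ortho over para C-alkylation, C- over O-alkylation and a single alkylation: the two ortho carbons of 1 are equivalent and less hindered than the para carbon between two benzyloxy groups, only the ortho adduct is drawn off as the lactol, and 4 no longer has the free phenol that makes 1 so nucleophilic.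

Step 2
Reactants: 4 (4R)-5,7-bis(benzyloxy)-4-propylchroman-2-ol
Product: 5 (4R)-5,7-bis(benzyloxy)-4-propylchroman-2-one
Conditions: Pr4N[RuO4] (5 mol%), NMO (1.5 equiv), 4 Å MS, CH2Cl2, rt
Reagents that add atoms: none
Why: Ley–Griffith oxidation: the perruthenate, reoxidised by NMO, converts the hemiacetal C–H of either anomer into the lactone carbonyl under neutral conditions that should leave the benzyl ethers and the non-enolisable benzylic stereocentre untouched.

Step 3
Reactants: 5 (4R)-5,7-bis(benzyloxy)-4-propylchroman-2-one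
Product: 6 methyl (3R)-3-[2,4-bis(benzyloxy)-6-hydroxyphenyl]hexanoate
Conditions: NaOMe (0.2 equiv), MeOH, 0 °C to rt; then AcOH
Reagents that add atoms: methanol, CO
Why: Base-catalysed transesterification of an aryl ester: methoxide opens the activated lactone, the large excess of methanol and the good phenoxide leaving group hold the equilibrium on the side of the open methyl ester, C3' is not acidic, and acidification before concentration should prevent relactonisation.

Step 4
Reactants: 7 tert-butyl (S)-3-hydroxybutanoate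
Product: 9 tert-butyl (2S,3S)-3-hydroxy-2-methylbutanoate, via dilithium alkoxide enolate 8 (not isolated)
Conditions: LiN(i-Pr)2 (commercial solution, 2.2 equiv), THF, −78 to −20 °C; MeI, DMPU, −78 to 0 °C; AcOH quench
Reagents that add atoms: iodomethane, CI
Why: Fráter–Seebach alkylation: double deprotonation gives a lithium-chelated alkoxide enolate whose face opposite the C3 methyl group is attacked by iodomethane, which should set C2 as (S), anti to the untouched (S)-carbinol.

Step 5
Reactants: 6 methyl (3R)-3-[2,4-bis(benzyloxy)-6-hydroxyphenyl]hexanoate; 9 tert-butyl (2S,3S)-3-hydroxy-2-methylbutanoate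
Product: 10 tert-butyl (2S,3R)-3-{3,5-bis(benzyloxy)-2-[(3R)-1-methoxy-1-oxohexan-3-yl]phenoxy}-2-methylbutanoate
Conditions: PPh3, DIAD, PhMe, 0 °C to rt
Reagents that add atoms: none
Why: Mitsunobu etherification: the secondary alcohol is activated as its alkoxyphosphonium ion and displaced by the phenoxide of 6 in an SN2 step, so the carbinol carbon (future C2) is inverted from (S) to (R) while the neighbouring methyl-bearing carbon (future C3) is untouched; the bulky tert-butyl ester is chosen to hold back elimination to the tiglate.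

Step 6
Reactants: 10 tert-butyl (2S,3R)-3-{3,5-bis(benzyloxy)-2-[(3R)-1-methoxy-1-oxohexan-3-yl]phenoxy}-2-methylbutanoate
Product: 11 (2S,3R)-3-{3,5-bis(benzyloxy)-2-[(3R)-1-methoxy-1-oxohexan-3-yl]phenoxy}-2-methylbutanoic acid
Conditions: CF3CO2H, Et3SiH (3 equiv), CH2Cl2, 0 °C
Reagents that add atoms: none
Why: Acidolysis of the tert-butyl ester through the tert-butyl cation, which Et3SiH reduces to 2-methylpropane before it can alkylate electron-rich ring A; the methyl ester, the benzyl ethers and the stereocentres should survive short exposure to cold acid.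

Step 7
Reactants: 11 (2S,3R)-3-{3,5-bis(benzyloxy)-2-[(3R)-1-methoxy-1-oxohexan-3-yl]phenoxy}-2-methylbutanoic acid
Product: 13 methyl (3R)-3-[(2R,3S)-5,7-bis(benzyloxy)-2,3-dimethyl-4-oxochroman-8-yl]hexanoate, via mixed trifluoroacetic anhydride 12 (not isolated)
Conditions: (CF3CO)2O (1.5 equiv), CH2Cl2, 0 °C
Reagents that add atoms: none
Why: Intramolecular Friedel–Crafts acylation: TFAA turns the acid into mixed anhydride 12, and the only free carbon ortho to O1 (C4a, also ortho to O5 and para to O7) attacks the acyl group to close six-membered ring B without a Lewis acid; the cold, base-free medium should keep the α-stereocentre (C3) from enolising, so the cis pair is kept.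

Step 8
Reactants: 13 methyl (3R)-3-[(2R,3S)-5,7-bis(benzyloxy)-2,3-dimethyl-4-oxochroman-8-yl]hexanoate
Product: 14 methyl (3R)-3-[(2R,3S)-5,7-dihydroxy-2,3-dimethyl-4-oxochroman-8-yl]hexanoate
Conditions: H2 (1 atm), Pd/C, EtOAc, rt
Reagents that add atoms: none
Why: Catalytic hydrogenolysis of the two benzyl aryl ethers; the phloroglucinol-type aryl ketone, the methyl ester and the three stereocentres are not touched, and the step is placed before the prenyl group exists because that alkene would be hydrogenated.

Step 9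
Reactants: 15 2-methylbut-3-en-2-ol
Product: 16 methyl (2-methylbut-3-en-2-yl) carbonate
Conditions: n-BuLi, THF, −78 °C; ClCO2Me, −78 °C to rt
Reagents that add atoms: methyl chloroformate, COC(=O)Cl
Why: Acylation of the lithium alkoxide of a tertiary alcohol with a chloroformate gives the mixed carbonate needed as allyl donor.

Step 10
Reactants: 14 methyl (3R)-3-[(2R,3S)-5,7-dihydroxy-2,3-dimethyl-4-oxochroman-8-yl]hexanoate; 16 methyl (2-methylbut-3-en-2-yl) carbonate
Product: 17 methyl (3R)-3-{(2R,3S)-5-hydroxy-2,3-dimethyl-7-[(2-methylbut-3-en-2-yl)oxy]-4-oxochroman-8-yl}hexanoate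
Conditions: Pd(PPh3)4 (5 mol%), 16 (1.1 equiv), THF, 0 °C
Reagents that add atoms: none
Why: Tsuji–Trost O-allylation: zerovalent palladium ionises 16 to a 1,1-dimethylallyl complex with loss of CO2 and methoxide, the methoxide deprotonates the more acidic 7-OH (5-OH is held in a hydrogen bond to C4=O), and the phenoxide attacks the more substituted allyl terminus to give the tertiary ether without strong base, which should spare the cis-2,3-dimethyl unit.

Step 11
Reactants: 17 methyl (3R)-3-{(2R,3S)-5-hydroxy-2,3-dimethyl-7-[(2-methylbut-3-en-2-yl)oxy]-4-oxochroman-8-yl}hexanoate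
Product: 19 methyl (3R)-3-[(2R,3S)-5,7-dihydroxy-2,3-dimethyl-6-(3-methylbut-2-enyl)-4-oxochroman-8-yl]hexanoate, via Claisen dienone 18 (not isolated)
Conditions: PhMe (degassed), 110 °C
Reagents that add atoms: none
Why: Aromatic Claisen rearrangement: the [3,3] shift moves the allyl group with transposition from O7 to C6, the only free ortho carbon (C8 is blocked), so the 1,1-dimethylallyl ether becomes a 3-methylbut-2-enyl group, and dienone 18 tautomerises to the phenol under neutral thermal conditions.

**Compound list**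

1 | 3,5-bis(benzyloxy)phenol | Oc1cc(OCc2ccccc2)cc(OCc2ccccc2)c1 | starting material
2 | (E)-hex-2-enal | CCC/C=C/C=O | starting material
3 | (3R)-3-[2,4-bis(benzyloxy)-6-hydroxyphenyl]hexanal | CCC[C@H](CC=O)c1c(O)cc(OCc2ccccc2)cc1OCc1ccccc1 | intermediate
4 | (4R)-5,7-bis(benzyloxy)-4-propylchroman-2-ol (both anomers) | CCC[C@@H]1CC(O)Oc2cc(OCc3ccccc3)cc(OCc3ccccc3)c21 | intermediate
5 | (4R)-5,7-bis(benzyloxy)-4-propylchroman-2-one | CCC[C@@H]1CC(=O)Oc2cc(OCc3ccccc3)cc(OCc3ccccc3)c21 | intermediate
6 | methyl (3R)-3-[2,4-bis(benzyloxy)-6-hydroxyphenyl]hexanoate | CCC[C@H](CC(=O)OC)c1c(O)cc(OCc2ccccc2)cc1OCc1ccccc1 | intermediate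
7 | tert-butyl (S)-3-hydroxybutanoate | C[C@H](O)CC(=O)OC(C)(C)C | starting material
8 | dilithium alkoxide enolate of 7 (lithium-chelated) | [Li+].[Li+].C[C@H]([O-])/C=C(\[O-])OC(C)(C)C | intermediate
9 | tert-butyl (2S,3S)-3-hydroxy-2-methylbutanoate | C[C@H](O)[C@H](C)C(=O)OC(C)(C)C | intermediate
10 | tert-butyl (2S,3R)-3-{3,5-bis(benzyloxy)-2-[(3R)-1-methoxy-1-oxohexan-3-yl]phenoxy}-2-methylbutanoate | CCC[C@H](CC(=O)OC)c1c(O[C@H](C)[C@H](C)C(=O)OC(C)(C)C)cc(OCc2ccccc2)cc1OCc1ccccc1 | intermediate
11 | (2S,3R)-3-{3,5-bis(benzyloxy)-2-[(3R)-1-methoxy-1-oxohexan-3-yl]phenoxy}-2-methylbutanoic acid | CCC[C@H](CC(=O)OC)c1c(O[C@H](C)[C@H](C)C(=O)O)cc(OCc2ccccc2)cc1OCc1ccccc1 | intermediate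
12 | (2S,3R)-3-{3,5-bis(benzyloxy)-2-[(3R)-1-methoxy-1-oxohexan-3-yl]phenoxy}-2-methylbutanoic trifluoroacetic anhydride | CCC[C@H](CC(=O)OC)c1c(O[C@H](C)[C@H](C)C(=O)OC(=O)C(F)(F)F)cc(OCc2ccccc2)cc1OCc1ccccc1 | intermediate
13 | methyl (3R)-3-[(2R,3S)-5,7-bis(benzyloxy)-2,3-dimethyl-4-oxochroman-8-yl]hexanoate | CCC[C@H](CC(=O)OC)c1c(OCc2ccccc2)cc(OCc2ccccc2)c2c1O[C@H](C)[C@H](C)C2=O | intermediate
14 | methyl (3R)-3-[(2R,3S)-5,7-dihydroxy-2,3-dimethyl-4-oxochroman-8-yl]hexanoate | CCC[C@H](CC(=O)OC)c1c(O)cc(O)c2c1O[C@H](C)[C@H](C)C2=O | intermediate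
15 | 2-methylbut-3-en-2-ol | CC(C)(O)C=C | starting material
16 | methyl (2-methylbut-3-en-2-yl) carbonate | COC(=O)OC(C)(C)C=C | intermediate
17 | methyl (3R)-3-{(2R,3S)-5-hydroxy-2,3-dimethyl-7-[(2-methylbut-3-en-2-yl)oxy]-4-oxochroman-8-yl}hexanoate | CCC[C@H](CC(=O)OC)c1c(OC(C)(C)C=C)cc(O)c2c1O[C@H](C)[C@H](C)C2=O | intermediate
18 | methyl (3R)-3-[(2R,3S)-5-hydroxy-2,3-dimethyl-6-(3-methylbut-2-enyl)-4,7-dioxo-3,4,6,7-tetrahydro-2H-chromen-8-yl]hexanoate (C6 epimers) | CCC[C@H](CC(=O)OC)C1=C2O[C@H](C)[C@H](C)C(=O)C2=C(O)C(CC=C(C)C)C1=O | intermediate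
19 | methyl (3R)-3-[(2R,3S)-5,7-dihydroxy-2,3-dimethyl-6-(3-methylbut-2-enyl)-4-oxochroman-8-yl]hexanoate | CCC[C@H](CC(=O)OC)c1c(O)c(CC=C(C)C)c(O)c2c1O[C@H](C)[C@H](C)C2=O | target

**Step count**

Total: 11 steps. Longest linear sequence: 9 steps (1, 2, 3, 5, 6, 7, 8, 10, 11); steps 4 and 9 are side branches.

**Steps most likely to fail**

Step 5. The activated β-oxyphosphonium ester may eliminate to the tiglate, or displacement at the hindered secondary carbon by the ortho-substituted phenoxide may be too slow, so little ether would form. The fallback sets out from 6 and comes back at 11, replacing steps 4 to 6. A palladium-catalysed asymmetric allylic etherification of 6 with (E)-2-methylbut-2-enyl methyl carbonate [Pd2(dba)3, the enantiomer of the bis(2-diphenylphosphinobenzamide) ligand of trans-1,2-diaminocyclohexane that gives (R), CH2Cl2] should give the branched ether methyl (3R)-3-[2,4-bis(benzyloxy)-6-{[(2R)-3-methylbut-3-en-2-yl]oxy}phenyl]hexanoate F1. Rhodium-catalysed hydroboration with catecholborane [RhCl(PPh3)3, THF], which is syn-selective for 1,1-disubstituted allylic ethers where the uncatalysed reaction is anti-selective, should give the boronate methyl (3R)-3-[2-{[(2R,3R)-4-(1,3,2-benzodioxaborol-2-yl)-3-methylbutan-2-yl]oxy}-4,6-bis(benzyloxy)phenyl]hexanoate F2. This is oxidised in the same flask (H2O2, pH 7 buffer) to the alcohol methyl (3R)-3-[2,4-bis(benzyloxy)-6-{[(2R,3R)-4-hydroxy-3-methylbutan-2-yl]oxy}phenyl]hexanoate F3. TEMPO (cat.) with PhI(OAc)2 in aqueous MeCN then takes F3 through the aldehyde methyl (3R)-3-[2,4-bis(benzyloxy)-6-{[(2R,3S)-3-methyl-4-oxobutan-2-yl]oxy}phenyl]hexanoate F4 to acid 11, and the route continues with step 7.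

Step 1. Enantioface discrimination may be insufficient with the aliphatic enal, and alkylation at the para carbon or a second alkylation of the product may compete. The fallback sets out from 1 and comes back at 5, replacing steps 1 and 2. Palladium-catalysed hydroarylation and lactonisation of 1 with ethyl hex-2-ynoate [Pd(OAc)2, NaOAc, HCO2H, rt] should give the coumarin 5,7-bis(benzyloxy)-4-propyl-2H-chromen-2-one F5. Its asymmetric conjugate reduction with copper hydride [Cu(OAc)2, the DTBM-SEGPHOS enantiomer that gives (R), (EtO)2MeSiH, t-BuOH, PhMe] should give lactone 5.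

Step 10. The phenoxide may attack the unsubstituted allyl terminus, giving the linear prenyl ether, which would lead to the wrong C6 isomer on rearrangement. The hindered 7-OH may also react slowly, or O5 may be etherified as well. The fallback sets out from 14 and comes back at 19, replacing steps 9 to 11. Iodination of the only free ring carbon with N-iodosuccinimide (DMF, 0 °C) should give methyl (3R)-3-[(2R,3S)-5,7-dihydroxy-6-iodo-2,3-dimethyl-4-oxochroman-8-yl]hexanoate F6. Stille coupling with tributyl(3-methylbut-2-enyl)stannane [Pd(PPh3)4, DMF, 80 °C] under neutral conditions should give 19 directly.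

**Further compounds**

F1 | step 5 | methyl (3R)-3-[2,4-bis(benzyloxy)-6-{[(2R)-3-methylbut-3-en-2-yl]oxy}phenyl]hexanoate | CCC[C@H](CC(=O)OC)c1c(O[C@H](C)C(C)=C)cc(OCc2ccccc2)cc1OCc1ccccc1
F2 | step 5 | methyl (3R)-3-[2-{[(2R,3R)-4-(1,3,2-benzodioxaborol-2-yl)-3-methylbutan-2-yl]oxy}-4,6-bis(benzyloxy)phenyl]hexanoate | CCC[C@H](CC(=O)OC)c1c(O[C@H](C)[C@H](C)CB2Oc3ccccc3O2)cc(OCc2ccccc2)cc1OCc1ccccc1
F3 | step 5 | methyl (3R)-3-[2,4-bis(benzyloxy)-6-{[(2R,3R)-4-hydroxy-3-methylbutan-2-yl]oxy}phenyl]hexanoate | CCC[C@H](CC(=O)OC)c1c(O[C@H](C)[C@H](C)CO)cc(OCc2ccccc2)cc1OCc1ccccc1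
F4 | step 5 | methyl (3R)-3-[2,4-bis(benzyloxy)-6-{[(2R,3S)-3-methyl-4-oxobutan-2-yl]oxy}phenyl]hexanoate | CCC[C@H](CC(=O)OC)c1c(O[C@H](C)[C@H](C)C=O)cc(OCc2ccccc2)cc1OCc1ccccc1
F5 | step 1 | 5,7-bis(benzyloxy)-4-propyl-2H-chromen-2-one | CCCC1=CC(=O)Oc2cc(OCc3ccccc3)cc(OCc3ccccc3)c12
F6 | step 10 | methyl (3R)-3-[(2R,3S)-5,7-dihydroxy-6-iodo-2,3-dimethyl-4-oxochroman-8-yl]hexanoate | CCC[C@H](CC(=O)OC)c1c(O)c(I)c(O)c2c1O[C@H](C)[C@H](C)C2=O
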